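**Strategy**

Ring C is opened at C4–C4a. Because the acyl carbon C4 is tied to ring A through O1, C2 and C3, it can reach only the two carbons ortho to O1. One of them (C8) carries the prenyl group, so it must bond to C4a, which is also para to O7 and the most electron-rich site of the ring. One intramolecular Friedel–Crafts acylation therefore closes ring C with full regiocontrol and leaves C2 untouched. The precursor is the (S)-3-aryl-3-aryloxypropanoic acid whose C2 already joins the prenylated chromene (ring B) to O1 of the O7-silylated 2-prenylresorcinol. That C2–O1 bond is set by iridium-catalysed asymmetric allylic etherification.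

Key step: step 13

Assumption: the (Sa,S,S)-phosphoramidite is taken to give the (S)-ether in step 10, by analogy with aryloxide additions to (E)-cinnamyl carbonates; the sense is to be confirmed on a model and the ligand antipode exchanged if it proves opposite.

**Route**

Step 1
Reactants: 1 resorcinol
Product: 2 1,3-bis(methoxymethoxy)benzene
Conditions: MOMCl (2.5 equiv), i-Pr2NEt (3 equiv), CH2Cl2, 0 °C → rt
Reagents that add atoms: chloromethyl methyl ether, COCCl
Why: Williamson-type O-alkylation of the two equivalent phenols installs the acetal groups that direct the metalation of step 2.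

Step 2
Reactants: 2 1,3-bis(methoxymethoxy)benzene; 3 prenyl bromide (1-bromo-3-methylbut-2-ene)
Product: 5 1,3-bis(methoxymethoxy)-2-(3-methylbut-2-en-1-yl)benzene, via 2-lithio-1,3-bis(methoxymethoxy)benzene 4 (not isolated)
Conditions: n-BuLi (1.1 equiv), THF, 0 °C → rt; then 3, −78 °C → rt
Reagents that add atoms: none
Why: Directed ortho-metalation, in which both acetal oxygens guide lithiation to the carbon between them, followed by SN2 displacement of bromide at the primary allylic carbon.

Step 3
Reactants: 5 1,3-bis(methoxymethoxy)-2-(3-methylbut-2-en-1-yl)benzene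
Product: 6 2-(3-methylbut-2-en-1-yl)benzene-1,3-diol (2-prenylresorcinol)
Conditions: HCl (1 M in MeOH), rt → 40 °C
Reagents that add atoms: none
Why: Acid-catalysed transacetalisation to methanol removes both methoxymethyl groups, and dilute acid with early work-up is chosen so that the ortho-prenylphenol does not close to a chroman.

Step 4
Reactants: 6 2-(3-methylbut-2-en-1-yl)benzene-1,3-diol
Product: 7 2-(3-methylbut-2-en-1-yl)-3-(triisopropylsilyloxy)phenol
Conditions: TIPSCl (1.0 equiv, slow addition), imidazole (2.2 equiv), DMF, 0 °C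
Reagents that add atoms: chlorotriisopropylsilane, CC(C)[Si](Cl)(C(C)C)C(C)C
Why: Imidazole-promoted silylation of one of two equivalent hydroxyls, so only one mono-silyl ether can form; diol and bis-silyl ether are separable and can be recycled.

Step 5
Reactants: 8 4-hydroxybenzaldehyde; 3 prenyl bromide (1-bromo-3-methylbut-2-ene)
Product: 10 4-hydroxy-3-(3-methylbut-2-en-1-yl)benzaldehyde, via potassium 4-formylphenoxide 9 (not isolated)
Conditions: KOH (1.1 equiv), H2O, rt; then 3 (1.0 equiv), rt
Reagents that add atoms: none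
Why: Ortho-C-alkylation of a phenoxide in water, where solvation of the oxygen diverts the ambident anion to carbon and the para position is blocked by the formyl group; a moderate return is accepted on inexpensive material.

Step 6
Reactants: 10 4-hydroxy-3-(3-methylbut-2-en-1-yl)benzaldehyde; 11 1,1-diethoxy-3-methylbut-2-ene (diethyl acetal of 3-methylbut-2-enal)
Product: 12 2,2-dimethyl-8-(3-methylbut-2-en-1-yl)-2H-chromene-6-carbaldehyde
Conditions: 3-picoline (0.25 equiv), p-xylene, 140 °C, EtOH distilled off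
Reagents that add atoms: none
Why: Pyridine-base-catalysed chromenylation of a phenol with an enal acetal: acetal exchange, carbon–carbon bond formation at the only free ortho position to an ortho-quinone methide, then oxa-6π electrocyclisation.

Step 7
Reactants: 12 2,2-dimethyl-8-(3-methylbut-2-en-1-yl)-2H-chromene-6-carbaldehyde
Product: 13 methyl (E)-3-[2,2-dimethyl-8-(3-methylbut-2-en-1-yl)-2H-chromen-6-yl]prop-2-enoate
Conditions: Ph3P=CHCO2Me (1.2 equiv), toluene, 80 °C
Reagents that add atoms: methyl (triphenylphosphoranylidene)acetate, COC(=O)C=P(c1ccccc1)(c1ccccc1)c1ccccc1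
Why: Wittig olefination with a stabilised ylide, which should give the E-alkene from an aromatic aldehyde.

Step 8
Reactants: 13 methyl (E)-3-[2,2-dimethyl-8-(3-methylbut-2-en-1-yl)-2H-chromen-6-yl]prop-2-enoate
Product: 14 (E)-3-[2,2-dimethyl-8-(3-methylbut-2-en-1-yl)-2H-chromen-6-yl]prop-2-en-1-ol
Conditions: i-Bu2AlH (2.5 equiv), CH2Cl2, −78 °C; aq. KNaC4H4O6
Reagents that add atoms: none
Why: 1,2-Reduction of a conjugated ester by an aluminium hydride at low temperature, which leaves all carbon–carbon double bonds untouched.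

Step 9
Reactants: 14 (E)-3-[2,2-dimethyl-8-(3-methylbut-2-en-1-yl)-2H-chromen-6-yl]prop-2-en-1-ol
Product: 15 (E)-3-[2,2-dimethyl-8-(3-methylbut-2-en-1-yl)-2H-chromen-6-yl]prop-2-en-1-yl methyl carbonate
Conditions: ClCO2Me (1.5 equiv), pyridine (2 equiv), CH2Cl2, 0 °C
Reagents that add atoms: methyl chloroformate, COC(Cl)=O
Why: O-Acylation of the primary allylic alcohol under mild base gives the linear carbonate needed for allylic substitution.

Step 10
Reactants: 7 2-(3-methylbut-2-en-1-yl)-3-(triisopropylsilyloxy)phenol; 15 (E)-3-[2,2-dimethyl-8-(3-methylbut-2-en-1-yl)-2H-chromen-6-yl]prop-2-en-1-yl methyl carbonate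
Product: 17 (S)-2,2-dimethyl-8-(3-methylbut-2-en-1-yl)-6-{1-[2-(3-methylbut-2-en-1-yl)-3-(triisopropylsilyloxy)phenoxy]prop-2-en-1-yl}-2H-chromene, via lithium 2-(3-methylbut-2-en-1-yl)-3-(triisopropylsilyloxy)phenoxide 16 (not isolated)
Conditions: 7 (1.5 equiv), n-BuLi (1.5 equiv), THF, 0 °C; then 15, [Ir(cod)Cl]2 (2 mol %), (Sa,S,S)-O,O′-(1,1′-binaphthalene-2,2′-diyl) N,N-bis(1-phenylethyl)phosphoramidite (4 mol %), THF, rt → 40 °C
Reagents that add atoms: none
Why: Iridium-catalysed asymmetric allylic etherification: the cyclometalated iridium–phosphoramidite complex ionises the carbonate to an allyl complex, the aryloxide attacks the aryl-substituted terminus (branched product), and the ligand fixes the face of attack so that C2 is set as (S).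

Step 11
Reactants: 17 the (S)-allyl aryl ether
Product: 19 (S)-3-[2,2-dimethyl-8-(3-methylbut-2-en-1-yl)-2H-chromen-6-yl]-3-[2-(3-methylbut-2-en-1-yl)-3-(triisopropylsilyloxy)phenoxy]propan-1-ol, via B-alkyl-9-borabicyclo[3.3.1]nonane 18 (not isolated)
Conditions: 9-BBN (1.2 equiv), THF, 0 °C → rt; then NaBO3·4H2O, THF/H2O, rt
Reagents that add atoms: sodium perborate, [Na+].[Na+].O[B-]1(O)OO[B-](O)(O)OO1
Why: Hydroboration–oxidation, in which the bulky borane should select the monosubstituted vinyl group over the trisubstituted prenyl alkenes and the hindered chromene alkene and place boron on the terminal carbon, while the mildly basic perborate spares the aryl silyl ether and C2 is not touched.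

Step 12
Reactants: 19 the (S)-3-aryl-3-aryloxypropan-1-ol
Product: 20 (S)-3-[2,2-dimethyl-8-(3-methylbut-2-en-1-yl)-2H-chromen-6-yl]-3-[2-(3-methylbut-2-en-1-yl)-3-(triisopropylsilyloxy)phenoxy]propanoic acid
Conditions: TEMPO (0.2 equiv), PhI(OAc)2 (2.5 equiv), MeCN/CH2Cl2/H2O, 0 °C → rt
Reagents that add atoms: water, O
Why: Oxoammonium-catalysed oxidation of a primary alcohol to the acid through the aldehyde hydrate under near-neutral conditions, so that the transient β-aryloxy aldehyde is oxidised on before it can eliminate aryloxide and the alkenes are left alone.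

Step 13
Reactants: 20 the (S)-3-aryl-3-aryloxypropanoic acid
Product: 22 (2S)-2-[2,2-dimethyl-8-(3-methylbut-2-en-1-yl)-2H-chromen-6-yl]-8-(3-methylbut-2-en-1-yl)-7-(triisopropylsilyloxy)chroman-4-one, via acid chloride 21 (not isolated)
Conditions: 1-chloro-N,N,2-trimethylprop-1-en-1-amine (1.2 equiv), CH2Cl2, 0 °C; then 2,6-di-tert-butyl-4-methylpyridine (1.5 equiv), SnCl4 (2.5 equiv), CH2Cl2 (0.01 M), −78 °C; aq. NaHCO3 quench at −78 °C
Reagents that add atoms: none
Why: The chloroenamine turns the acid into acyl chloride 21 without releasing acid; SnCl4 then polarises it to an acylium-type electrophile that attacks the arene carbon ortho to O1 and para to the silyloxy group (the future C4a), and the Wheland intermediate rearomatises by losing a proton to the hindered pyridine. The closest known reaction type is the intramolecular Friedel–Crafts acylation of 3-aryloxypropanoyl chlorides to chroman-4-ones. Ring C closes in a 6-exo mode at the acyl carbon (the C=O stays outside the ring), forming C4–C4a. No stereocentre is created; C2 is carried through unchanged provided the para-alkoxybenzylic C2–O1 bond does not ionise, which −78 °C, the absence of free HCl and the cold quench are meant to ensure. Regioselectivity is secured by the substrate: the O1–C2–C3 tether reaches only the two carbons ortho to O1, and the other one (C8) bears the prenyl group. Chemoselectivity over the three alkenes rests on the ring closure at the doubly oxygen-activated carbon being faster than any intermolecular acylation at high dilution.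

Step 14
Reactants: 22 the (2S)-7-O-triisopropylsilyl flavanone
Product: 23 (2S)-2-[2,2-dimethyl-8-(3-methylbut-2-en-1-yl)-2H-chromen-6-yl]-7-hydroxy-8-(3-methylbut-2-en-1-yl)chroman-4-one (target)
Conditions: Bu4NF (1.2 equiv), AcOH (1.5 equiv), THF, 0 °C
Reagents that add atoms: none
Why: Fluoride-mediated cleavage of the aryl silyl ether, buffered with acetic acid so that the medium never becomes basic enough to open ring C by retro-oxa-Michael reaction and scramble C2.

**Compound list**

1 | resorcinol | Oc1cccc(O)c1 | starting material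
2 | 1,3-bis(methoxymethoxy)benzene | COCOc1cccc(OCOC)c1 | intermediate
3 | prenyl bromide (1-bromo-3-methylbut-2-ene) | CC(C)=CCBr | starting material
4 | 2-lithio-1,3-bis(methoxymethoxy)benzene | [Li]c1c(OCOC)cccc1OCOC | intermediate
5 | 1,3-bis(methoxymethoxy)-2-(3-methylbut-2-en-1-yl)benzene | COCOc1cccc(OCOC)c1CC=C(C)C | intermediate
6 | 2-(3-methylbut-2-en-1-yl)benzene-1,3-diol | CC(C)=CCc1c(O)cccc1O | intermediate
7 | 2-(3-methylbut-2-en-1-yl)-3-(triisopropylsilyloxy)phenol | CC(C)=CCc1c(O)cccc1O[Si](C(C)C)(C(C)C)C(C)C | intermediate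
8 | 4-hydroxybenzaldehyde | O=Cc1ccc(O)cc1 | starting material
9 | potassium 4-formylphenoxide | [K+].[O-]c1ccc(C=O)cc1 | intermediate
10 | 4-hydroxy-3-(3-methylbut-2-en-1-yl)benzaldehyde | CC(C)=CCc1cc(C=O)ccc1O | intermediate
11 | 1,1-diethoxy-3-methylbut-2-ene | CCOC(OCC)C=C(C)C | starting material
12 | 2,2-dimethyl-8-(3-methylbut-2-en-1-yl)-2H-chromene-6-carbaldehyde | CC(C)=CCc1cc(C=O)cc2C=CC(C)(C)Oc12 | intermediate
13 | methyl (E)-3-[2,2-dimethyl-8-(3-methylbut-2-en-1-yl)-2H-chromen-6-yl]prop-2-enoate | COC(=O)/C=C/c1cc(CC=C(C)C)c2OC(C)(C)C=Cc2c1 | intermediate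
14 | (E)-3-[2,2-dimethyl-8-(3-methylbut-2-en-1-yl)-2H-chromen-6-yl]prop-2-en-1-ol | OC/C=C/c1cc(CC=C(C)C)c2OC(C)(C)C=Cc2c1 | intermediate
15 | (E)-3-[2,2-dimethyl-8-(3-methylbut-2-en-1-yl)-2H-chromen-6-yl]prop-2-en-1-yl methyl carbonate | COC(=O)OC/C=C/c1cc(CC=C(C)C)c2OC(C)(C)C=Cc2c1 | intermediate
16 | lithium 2-(3-methylbut-2-en-1-yl)-3-(triisopropylsilyloxy)phenoxide | [Li+].[O-]c1cccc(O[Si](C(C)C)(C(C)C)C(C)C)c1CC=C(C)C | intermediate
17 | (S)-2,2-dimethyl-8-(3-methylbut-2-en-1-yl)-6-{1-[2-(3-methylbut-2-en-1-yl)-3-(triisopropylsilyloxy)phenoxy]prop-2-en-1-yl}-2H-chromene | C=C[C@H](Oc1cccc(O[Si](C(C)C)(C(C)C)C(C)C)c1CC=C(C)C)c1cc(CC=C(C)C)c2OC(C)(C)C=Cc2c1 | intermediate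
18 | 9-{(S)-3-[2,2-dimethyl-8-(3-methylbut-2-en-1-yl)-2H-chromen-6-yl]-3-[2-(3-methylbut-2-en-1-yl)-3-(triisopropylsilyloxy)phenoxy]propyl}-9-borabicyclo[3.3.1]nonane | C1CCC2CCCC1B2CC[C@H](Oc1cccc(O[Si](C(C)C)(C(C)C)C(C)C)c1CC=C(C)C)c1cc(CC=C(C)C)c2OC(C)(C)C=Cc2c1 | intermediate
19 | (S)-3-[2,2-dimethyl-8-(3-methylbut-2-en-1-yl)-2H-chromen-6-yl]-3-[2-(3-methylbut-2-en-1-yl)-3-(triisopropylsilyloxy)phenoxy]propan-1-ol | OCC[C@H](Oc1cccc(O[Si](C(C)C)(C(C)C)C(C)C)c1CC=C(C)C)c1cc(CC=C(C)C)c2OC(C)(C)C=Cc2c1 | intermediate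
20 | (S)-3-[2,2-dimethyl-8-(3-methylbut-2-en-1-yl)-2H-chromen-6-yl]-3-[2-(3-methylbut-2-en-1-yl)-3-(triisopropylsilyloxy)phenoxy]propanoic acid | OC(=O)C[C@H](Oc1cccc(O[Si](C(C)C)(C(C)C)C(C)C)c1CC=C(C)C)c1cc(CC=C(C)C)c2OC(C)(C)C=Cc2c1 | intermediate
21 | (S)-3-[2,2-dimethyl-8-(3-methylbut-2-en-1-yl)-2H-chromen-6-yl]-3-[2-(3-methylbut-2-en-1-yl)-3-(triisopropylsilyloxy)phenoxy]propanoyl chloride | ClC(=O)C[C@H](Oc1cccc(O[Si](C(C)C)(C(C)C)C(C)C)c1CC=C(C)C)c1cc(CC=C(C)C)c2OC(C)(C)C=Cc2c1 | intermediate
22 | (2S)-2-[2,2-dimethyl-8-(3-methylbut-2-en-1-yl)-2H-chromen-6-yl]-8-(3-methylbut-2-en-1-yl)-7-(triisopropylsilyloxy)chroman-4-one | CC(C)=CCc1cc([C@@H]2CC(=O)c3ccc(O[Si](C(C)C)(C(C)C)C(C)C)c(CC=C(C)C)c3O2)cc2c1OC(C)(C)C=C2 | intermediate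
23 | (2S)-2-[2,2-dimethyl-8-(3-methylbut-2-en-1-yl)-2H-chromen-6-yl]-7-hydroxy-8-(3-methylbut-2-en-1-yl)chroman-4-one | CC(C)=CCc1cc([C@@H]2CC(=O)c3ccc(O)c(CC=C(C)C)c3O2)cc2c1OC(C)(C)C=C2 | target

**Totals**

Total step count: 14.
Longest linear sequence: 10 steps (steps 5–14, from 4-hydroxybenzaldehyde 8); the resorcinol branch (steps 1–4) joins at step 10.

**Steps most likely to fail**

Step 13. The Lewis acid may ionise the electron-rich benzylic C2–O1 bond. Before ring closure this would mean β-elimination of the aryloxide; after it, reversible opening of ring C through the O1-conjugated ketone. Either way the configuration at C2 would erode, and any HCl not intercepted could add to the prenyl or chromene alkenes. The fallback no longer carries the stereocentre through the acylation but restores it afterwards by resolution. It sets out from acid 20, which is cyclised through 21 with SnCl4 at −40 °C to complete conversion without regard to configuration, giving the racemic or scalemic 2-[2,2-dimethyl-8-(3-methylbut-2-en-1-yl)-2H-chromen-6-yl]-8-(3-methylbut-2-en-1-yl)-7-(triisopropylsilyloxy)chroman-4-one F1. Asymmetric transfer hydrogenation under kinetic-resolution conditions (Cp*RhCl[(R,R)-TsDPEN] (cat.), HCO2H/Et3N, EtOAc, rt, stopped near half conversion) is a known way to resolve racemic flavanones. It should reduce the (2R)-ketone to the cis-configured (2R,4R)-2-[2,2-dimethyl-8-(3-methylbut-2-en-1-yl)-2H-chromen-6-yl]-8-(3-methylbut-2-en-1-yl)-7-(triisopropylsilyloxy)chroman-4-ol F2 and leave the (2S)-ketone. The catalyst antipode is to be the one that consumes the (2R)-ketone. Chromatographic separation returns the route at 22.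

Step 10. The electron-rich branched ether may re-ionise at the metal, and the ortho-substituted aryloxide may attack the allyl complex slowly, so that both the branched-to-linear ratio and the enantiomeric purity fall. The fallback makes the C2–O1 bond by substitution with inversion at a carbinol centre. It sets out from ester 13. Copper-catalysed asymmetric conjugate borylation (CuCl, NaOt-Bu, a Josiphos-type ferrocenyl diphosphine, B2pin2, MeOH, THF, rt; ligand antipode chosen for the (R)-product) gives methyl (3R)-3-[2,2-dimethyl-8-(3-methylbut-2-en-1-yl)-2H-chromen-6-yl]-3-(4,4,5,5-tetramethyl-1,3,2-dioxaborolan-2-yl)propanoate F3. This is oxidised in the same flask (NaBO3·4H2O, THF/H2O) with retention to methyl (3R)-3-[2,2-dimethyl-8-(3-methylbut-2-en-1-yl)-2H-chromen-6-yl]-3-hydroxypropanoate F4. Mitsunobu etherification with phenol 7 (PPh3, diisopropyl azodicarboxylate, toluene, 0 °C) inverts the carbinol carbon and gives methyl (3S)-3-[2,2-dimethyl-8-(3-methylbut-2-en-1-yl)-2H-chromen-6-yl]-3-[2-(3-methylbut-2-en-1-yl)-3-(triisopropylsilyloxy)phenoxy]propanoate F5. Reduction with i-Bu2AlH (CH2Cl2, −78 °C) returns the route at alcohol 19, and steps 8, 9 and 11 are then not needed.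

Step 6. The phenol is deactivated by the para-formyl group and hindered by the ortho-prenyl group, so it may fail to enter the acetal-exchange and electrocyclisation cascade, leaving the acetal to oligomerise. The fallback builds the pyran ring by a sigmatropic sequence and sets out from phenol 10. Copper-catalysed O-alkylation with 3-chloro-3-methylbut-1-yne (DBU, CuCl2·2H2O (cat.), MeCN, 0 °C) gives 3-(3-methylbut-2-en-1-yl)-4-[(2-methylbut-3-yn-2-yl)oxy]benzaldehyde F6. Heating (N,N-diethylaniline, 190 °C) should trigger the aromatic propargyl Claisen rearrangement to the free ortho position, 1,5-hydrogen shift and oxa-6π electrocyclisation, returning the route at chromene aldehyde 12.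

**Further compounds**

F1 | step 13 | rac-2-[2,2-dimethyl-8-(3-methylbut-2-en-1-yl)-2H-chromen-6-yl]-8-(3-methylbut-2-en-1-yl)-7-(triisopropylsilyloxy)chroman-4-one | CC(C)=CCc1cc(C2CC(=O)c3ccc(O[Si](C(C)C)(C(C)C)C(C)C)c(CC=C(C)C)c3O2)cc2c1OC(C)(C)C=C2
F2 | step 13 | (2R,4R)-2-[2,2-dimethyl-8-(3-methylbut-2-en-1-yl)-2H-chromen-6-yl]-8-(3-methylbut-2-en-1-yl)-7-(triisopropylsilyloxy)chroman-4-ol | CC(C)=CCc1cc([C@H]2C[C@@H](O)c3ccc(O[Si](C(C)C)(C(C)C)C(C)C)c(CC=C(C)C)c3O2)cc2c1OC(C)(C)C=C2
F3 | step 10 | methyl (3R)-3-[2,2-dimethyl-8-(3-methylbut-2-en-1-yl)-2H-chromen-6-yl]-3-(4,4,5,5-tetramethyl-1,3,2-dioxaborolan-2-yl)propanoate | COC(=O)C[C@@H](B1OC(C)(C)C(C)(C)O1)c1cc(CC=C(C)C)c2OC(C)(C)C=Cc2c1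
F4 | step 10 | methyl (3R)-3-[2,2-dimethyl-8-(3-methylbut-2-en-1-yl)-2H-chromen-6-yl]-3-hydroxypropanoate | COC(=O)C[C@@H](O)c1cc(CC=C(C)C)c2OC(C)(C)C=Cc2c1
F5 | step 10 | methyl (3S)-3-[2,2-dimethyl-8-(3-methylbut-2-en-1-yl)-2H-chromen-6-yl]-3-[2-(3-methylbut-2-en-1-yl)-3-(triisopropylsilyloxy)phenoxy]propanoate | COC(=O)C[C@H](Oc1cccc(O[Si](C(C)C)(C(C)C)C(C)C)c1CC=C(C)C)c1cc(CC=C(C)C)c2OC(C)(C)C=Cc2c1
F6 | step 6 | 3-(3-methylbut-2-en-1-yl)-4-[(2-methylbut-3-yn-2-yl)oxy]benzaldehyde | C#CC(C)(C)Oc1ccc(C=O)cc1CC=C(C)C
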